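## The problem

Target **16** is a chroman (O1, C2, C3, C4, C4a, C5–C8, C8a) whose C2 is also C2' of a 3,3-dimethylbicyclo[2.2.1]heptane (C1' the bridgehead on C2, C3' the CMe2 carbon, C7' the one-carbon bridge). The arene carries hydroxyls at C5 and C7 and formyl groups at C6 and C8, and C4 bears an isobutyl group. The spiro carbon is a fully substituted ether carbon wedged between quaternary C3' and bridgehead C1', with O1 on the endo face and C3 on the exo face of the bicycle, so one C–O and one C–C bond must be made at a neopentyl position with a defined facial sense. Of the four stereocentres (2R, 4S, 1'R, 4'S), C1' and C4' come as a pair from the terpene and can direct C2, because reagents reach a C2' carbonyl from the exo side; C2 is then the only lever on C4, across the pyran ring. A simple conformational model says the lever exists: with C3' axial its exo-methyl would lie over C4, so C1' should be axial and C3' equatorial, and only the (4S) epimer can then keep isobutyl pseudo-equatorial. The target is therefore expected to be the more stable C4 epimer. The diformylresorcinol is acidic, chelating and easily oxidised and should appear last. The tertiary O1–C2 ether sits on a camphene-type carbon whose cation would undergo Wagner–Meerwein shifts, so strong protic or Lewis acids are kept away once the pyran exists. The feature that opens the structure is a pair of complementary three-atom units: O1–C2–C3 is an oxygen and a carbon nucleophile in a 1,3 relationship, latent in the spiro epoxide of camphenilone, and C4–C4a–C8a is a carbonyl carbon and a fluorine-bearing aromatic carbon in a 1,3 relationship, with both methoxy groups meta to fluorine.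

## Retrosynthesis

**16 to 15.** The two O–CH3 bonds at C5 and C7 are cut last. The neighbouring option, formylating a free resorcinol at the end, would require cleaving unactivated methyl ethers earlier, which in practice means hot acid or a boron halide on the sensitive spiro ether. In dialdehyde **15** each methoxy group is ortho or para to a formyl group, so a soft nucleophile can remove the methyl groups by SN2 and cannot touch the tertiary ether. The forward step must cleave both ethers and spare the aldehydes and the pyran.

**15 to 13.** The C6–CHO and C8–CHO bonds are cut to a 6,8-dilithio arene **14**, generated from dibromide **13**. An electrophilic double formylation would have to place the second formyl group on a ring already deactivated by the first, under Lewis acid. The anionic route reverses the polarity and uses the flanking oxygens to stabilise each C–Li bond. The precursor loses two carbons and both carbonyl groups.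

**13 to 12.** The two C–Br bonds are cut. C6 and C8 are the only free positions of chroman **12** and both are doubly activated, so exhaustive bromination raises no regiochemical question.

**12 to 11.** The C4–H bond (with C3–H) is cut, which removes the C4 stereocentre and leads to chromene **11**. Setting C4 in an open chain would need a second source of chirality; here the spiro centre is asked to do it. The forward reaction must place hydrogen on the face of C4 syn to C1', which is the face leading to the more stable epimer.

**11 to 10.** Water is added back across C3=C4 to give tertiary benzylic alcohol **10**. Its C4 configuration is irrelevant, which frees the preceding step from any stereochemical demand at that carbon.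

**10 to 4 and 7.** This is the central cut: C3–C4 and O1–C8a are broken together. That divides the pyran into spiro epoxide **4**, which on two-electron reduction becomes the C3-lithio C2-alkoxide **8**, and ortho-fluoroaryl ketone **7**. Cutting only O1–C8a or only C3–C4 would leave an open-chain precursor with the hindered C2 centre still to be made. The double cut returns two fragments of ten and thirteen carbons, each one or two steps from commercial material, and carries the endo C2–O bond through unchanged. The forward reaction asks for regioselective epoxide opening, carbonyl addition to a hindered enolisable ketone (giving dialkoxide **9**), and displacement of fluoride by a hindered alkoxide.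

**4 to 2 and 3.** The epoxide CH2–C2 and CH2–O bonds are cut to camphenilone **2** and the methylene of trimethylsulfonium iodide **3**. Epoxidising camphene directly would bring oxygen in on the exo face, the wrong one. Adding a methylene nucleophile to the ketone brings carbon in exo and leaves oxygen endo.

**2 to 1.** The C=O bond of **2** is traced to the exocyclic C=CH2 of (−)-camphene **1**, which supplies C1' and C4' in the required absolute configuration.

**7 to 5 and 6.** The aryl–acyl bond is cut to 1-fluoro-3,5-dimethoxybenzene **5** and isovaleryl chloride **6**. The position between fluorine and methoxy is para to the other methoxy group and less crowded than the position between the two methoxy groups, so one acylation should give the required substitution pattern.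

## Roads not taken

**Alternative 1:** The benzene ring is built last, by forming C4a–C5, C5–C6 and C7–C8 on a preformed spiro dihydropyran. Irradiation of diazoketone A1 with siloxyalkyne A2 would trigger a Wolff rearrangement (C8a migrates to the diazo carbon, the future C8) and (2+2) addition of the alkyne. Heating would then open the four-membered ring and a six-electron closure would form C4a–C5, giving phenol A3.
- Merits: C2 and C4 are fixed before any arene chemistry. The arene is born with the C6 carbon and three differentiated oxygens. The silyl groups come off under neutral fluoride conditions, which is gentler than the thiolate demethylation of the chosen plan. No substitution on an electron-rich ring is needed.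
- Weak points: A1 needs C2 and C4 set in a dihydropyran. The obvious access, cycloaddition of an oxadiene to **1**, would have to bring oxygen to the endo face, and nothing in **1** secures that. Making the diazoketone costs further steps. After A3 a C8 formylation, two desilylations and an oxidation remain.
- Comparison: this road is several steps longer and less secure at C2, but it has the better endgame. The chosen plan sets against it a known facial bias at C2 and two fragments that are each made in one or two steps.

**Alternative 2:** The C3=C4 double bond is cut. The second-generation Hoveyda–Grubbs catalyst would join the vinyl group on C2 of diene A4 to its 1,1-disubstituted styrene with loss of ethylene, giving chromene A5, which is identical with **11**.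
- Merits: every step is a known reaction type, which is a real advantage over a key step that is untested as one pot. The O1–C8a bond would be made while the ortho carbonyl of **7** still activates fluoride.
- Weak points: that etherification is intermolecular and uses a very hindered tertiary alkoxide. The doubly ortho-substituted ketone must then be methylenated. Metathesis must start at a vinyl group on a fully substituted carbon between C3' and C1' and form a trisubstituted styrenic alkene beside the C5 methoxy group. From **2** this takes four steps to A5, against three to **11**.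
- Comparison: both roads share the same downstream chemistry and the same C4 question. The chosen plan saves a step, avoids ruthenium and turns the etherification into a ring closure. Alternative 2 keeps the merit of precedent.

**Alternative 3:** Only O1–C8a is cut, at an aromatic C–H bond. Anodic oxidation of carbinol A6 (carbon anode, hexafluoroisopropanol, Bu4NPF6, 2,6-lutidine) would give an arene radical cation that the endo hydroxyl traps at the ortho carbon. Further oxidation and proton loss would give A7, identical with **12**.
- Merits: no halogen is needed and the two ortho positions are equivalent. C4 is already in place, so the hydrogenation question of the chosen plan does not arise; on that point this road is better.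
- Weak points: C4 must be set in an open chain remote from the terpene, by a separate asymmetric step matched to **1**. The chain must be attached to hindered **2** through a β-branched organometallic. A7 has three oxygen donors and is more easily oxidised than A6, so over-oxidation threatens. The radical cation can lose its tertiary benzylic proton at C4. The hindered alcohol is a slow trap.
- Comparison: the chosen plan sets against it a C4 centre derived from the ring itself with no second source of chirality, and a ring closure whose site is fixed by fluorine.

Key step: step 4

Assumption: (1S,4R)-(−)-camphene is used enantiomerically pure (material of lower purity would be upgraded first), because no later step corrects the enantiomeric ratio.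

Assumption: **10** is expected as a mixture of C4 epimers; one is drawn and both serve.

## Route

Step 1
Reactants: 1 (1S,4R)-(−)-camphene
Product: 2 (1R,4S)-camphenilone (3,3-dimethylbicyclo[2.2.1]heptan-2-one)
Conditions: O3, CH2Cl2–MeOH, −78 °C; Me2S, −78 °C → rt
Reagents that add atoms: ozone, [O-][O+]=O
Why: Ozonolysis of the exocyclic 1,1-disubstituted alkene with reductive work-up gives the non-enolisable ketone; the bridgeheads are untouched and only their locants change.

Step 2
Reactants: 2 (1R,4S)-camphenilone; 3 trimethylsulfonium iodide
Product: 4 (1R,2R,4S)-3,3-dimethylspiro[bicyclo[2.2.1]heptane-2,2'-oxirane] (oxygen endo, CH2 exo)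
Conditions: 3, n-BuLi, THF, −10 °C; then 2, −10 °C → rt
Reagents that add atoms: none
Why: Corey–Chaykovsky epoxidation; dimethylsulfonium methylide adds irreversibly to the carbonyl from the exo face, away from the endo hydrogens of the two-carbon bridge, so after ring closure the methylene is exo and the oxygen endo, and the ketone cannot enolise.

Step 3
Reactants: 5 1-fluoro-3,5-dimethoxybenzene; 6 3-methylbutanoyl chloride (isovaleryl chloride)
Product: 7 1-(2-fluoro-4,6-dimethoxyphenyl)-3-methylbutan-1-one
Conditions: SnCl4, CH2Cl2, −10 °C → rt
Reagents that add atoms: none
Why: Friedel–Crafts acylation at the position para to one methoxy group and ortho to the other, which is less crowded than the position between the two methoxy groups; SnCl4 is mild enough to leave the ortho methyl ether intact.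

Step 4
Reactants: 4 (1R,2R,4S)-3,3-dimethylspiro[bicyclo[2.2.1]heptane-2,2'-oxirane]; 7 1-(2-fluoro-4,6-dimethoxyphenyl)-3-methylbutan-1-one
Product: 10 (2R,1'R,4'S)-4-isobutyl-5,7-dimethoxy-3',3'-dimethylspiro[chromane-2,2'-bicyclo[2.2.1]heptan]-4-ol (C4 epimers), via β-lithio alkoxide 8 (not isolated), via open-chain fluoroaryl dialkoxide 9 (not isolated)
Conditions: LiDBB (lithium 4,4'-di-tert-butylbiphenylide, 1.95 equiv per 4), THF, −78 °C; CeCl3, −78 °C; 7 (limiting), −78 → 0 °C; then KOt-Bu, DMPU, 65 °C
Reagents that add atoms: none
Why: Proposed new method: two electrons from LiDBB cleave the CH2–O bond of 4, the less substituted carbanion being the one formed, so 8 carries a primary C3–Li bond and an intact endo C2–O–Li bond. Below −70 °C 8 does not lose Li2O, and once complexed with CeCl3 it is nucleophilic but weakly basic and adds to the hindered, enolisable carbonyl of 7, forming C3–C4 and dialkoxide 9. KOt-Bu and DMPU then supply potassium counter-ions and loosen the ion pair, and the C2 alkoxide attacks C8a by intramolecular addition–elimination through a Meisenheimer intermediate (a six-membered, 6-exo-trig-type closure) with loss of fluoride, forming O1–C8a and the pyran ring. The closest known reaction types are the reductive lithiation of epoxides to β-lithio alkoxides with carbonyl trapping to 1,3-diols, and the base-mediated cyclisation of 3-(2-fluoroaryl)propanols to chromans; joining them in one flask is what is new. The only new stereocentre, C4, is uncontrolled and need not be controlled because step 5 removes it, while C2 keeps the configuration of 4 because its C–O bond is never broken. Regioselectivity of the epoxide opening rests on carbanion stability, and the choice between the two alkoxides rests on ring size, since the C4 alkoxide could only close a four-membered ring; both methoxy groups are meta to fluorine and assist inductively. LiDBB is kept in slight deficit to 4 so that no radical anion remains to reduce 7 or its C–F bond.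

Step 5
Reactants: 10 (2R,1'R,4'S)-4-isobutyl-5,7-dimethoxy-3',3'-dimethylspiro[chromane-2,2'-bicyclo[2.2.1]heptan]-4-ol
Product: 11 (1'R,4'S)-4-isobutyl-5,7-dimethoxy-3',3'-dimethylspiro[2H-chromene-2,2'-bicyclo[2.2.1]heptane] (O1 endo as in 4)
Conditions: MsCl, Et3N, DMAP (cat.), CH2Cl2, 0 °C → rt
Reagents that add atoms: none
Why: Sulfene-type mesylation of the tertiary benzylic alcohol, then E1 loss of a C3 proton from a cation stabilised by three ortho/para oxygens, all under amine buffering so the spiro ether never meets free acid; a side-chain double-bond isomer, if formed, would pass through the same C4 radical in step 6.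

Step 6
Reactants: 11 (1'R,4'S)-4-isobutyl-5,7-dimethoxy-3',3'-dimethylspiro[2H-chromene-2,2'-bicyclo[2.2.1]heptane]
Product: 12 (2R,4S,1'R,4'S)-4-isobutyl-5,7-dimethoxy-3',3'-dimethylspiro[chromane-2,2'-bicyclo[2.2.1]heptane]
Conditions: Mn(dpm)3 (cat.; dpm = 2,2,6,6-tetramethylheptane-3,5-dionate), PhSiH3, t-BuOOH, i-PrOH, rt, degassed
Reagents that add atoms: none
Why: Metal-hydride hydrogen-atom-transfer hydrogenation; the manganese hydride gives hydrogen to C3 and the tertiary benzylic C4 radical takes the second hydrogen through a late, product-like transition state. This should favour the (4S) epimer, the only one that keeps C1' axial, C3' equatorial and isobutyl pseudo-equatorial; the 4-epimer would press isobutyl against H–C1' or bring the exo-methyl of C3' over C4.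

Step 7
Reactants: 12 (2R,4S,1'R,4'S)-4-isobutyl-5,7-dimethoxy-3',3'-dimethylspiro[chromane-2,2'-bicyclo[2.2.1]heptane]
Product: 13 (2R,4S,1'R,4'S)-6,8-dibromo-4-isobutyl-5,7-dimethoxy-3',3'-dimethylspiro[chromane-2,2'-bicyclo[2.2.1]heptane]
Conditions: NBS (2.1 equiv), MeCN, 0 °C → rt, dark
Reagents that add atoms: N-bromosuccinimide, O=C1CCC(=O)N1Br
Why: Electrophilic aromatic bromination; C6 and C8 are the only free ring positions and each is ortho/para to oxygen donors, and ionic conditions in the dark leave the benzylic C4–H alone.

Step 8
Reactants: 13 (2R,4S,1'R,4'S)-6,8-dibromo-4-isobutyl-5,7-dimethoxy-3',3'-dimethylspiro[chromane-2,2'-bicyclo[2.2.1]heptane]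
Product: 15 (2R,4S,1'R,4'S)-4-isobutyl-5,7-dimethoxy-3',3'-dimethylspiro[chromane-2,2'-bicyclo[2.2.1]heptane]-6,8-dicarbaldehyde, via 6,8-dilithio chroman 14 (not isolated)
Conditions: t-BuLi (4.4 equiv), THF, −78 °C; DMF, −78 °C → rt; aq. NH4Cl
Reagents that add atoms: N,N-dimethylformamide, CN(C)C=O
Why: Double bromine–lithium exchange gives 14, in which each C–Li bond is flanked by two coordinating oxygens; formylation with DMF gives stable lithium hemiaminal alkoxides that release both aldehydes only on work-up.

Step 9
Reactants: 15 (2R,4S,1'R,4'S)-4-isobutyl-5,7-dimethoxy-3',3'-dimethylspiro[chromane-2,2'-bicyclo[2.2.1]heptane]-6,8-dicarbaldehyde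
Product: 16 (2R,4S,1'R,4'S)-5,7-dihydroxy-4-isobutyl-3',3'-dimethylspiro[chromane-2,2'-bicyclo[2.2.1]heptane]-6,8-dicarbaldehyde (CNP0150011.1)
Conditions: NaSEt (excess), DMF, 110 °C; aq. HCl
Reagents that add atoms: none
Why: Nucleophilic demethylation by SN2 attack of thiolate on the methyl groups, each departing aryloxide being stabilised by ortho/para formyl groups; the tertiary O1–C2 ether cannot react this way, thiolate addition to the aldehydes is reversible, and C4 is not activated by the formyl groups, which are meta to C4a.

## Compound list

1 | (1S,4R)-(−)-camphene | C=C1[C@@H]2CC[C@@H](C2)C1(C)C | starting material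
2 | (1R,4S)-camphenilone (3,3-dimethylbicyclo[2.2.1]heptan-2-one) | O=C1[C@@H]2CC[C@@H](C2)C1(C)C | intermediate
3 | trimethylsulfonium iodide | C[S+](C)C.[I-] | starting material
4 | (1R,2R,4S)-3,3-dimethylspiro[bicyclo[2.2.1]heptane-2,2'-oxirane], oxygen endo | C1O[C@@]12[C@@H]3CC[C@@H](C3)C2(C)C | intermediate
5 | 1-fluoro-3,5-dimethoxybenzene | COc1cc(F)cc(OC)c1 | starting material
6 | 3-methylbutanoyl chloride (isovaleryl chloride) | CC(C)CC(=O)Cl | starting material
7 | 1-(2-fluoro-4,6-dimethoxyphenyl)-3-methylbutan-1-one | CC(C)CC(=O)c1c(F)cc(OC)cc1OC | intermediate
8 | lithium (1R,4S)-2-exo-(lithiomethyl)-3,3-dimethylbicyclo[2.2.1]heptan-2-endo-olate | [Li]C[C@@]1(O[Li])[C@@H]2CC[C@@H](C2)C1(C)C | intermediate (not isolated)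
9 | dialkoxide of 2-[2-(2-fluoro-4,6-dimethoxyphenyl)-2-hydroxy-4-methylpentyl]-3,3-dimethylbicyclo[2.2.1]heptan-2-endo-ol, drawn as the dilithium salt, both carbinol epimers | CC(C)CC(O[Li])(C[C@@]1(O[Li])[C@@H]2CC[C@@H](C2)C1(C)C)c1c(F)cc(OC)cc1OC | intermediate (not isolated)
10 | (2R,1'R,4'S)-4-isobutyl-5,7-dimethoxy-3',3'-dimethylspiro[chromane-2,2'-bicyclo[2.2.1]heptan]-4-ol, C4 epimers, (4R) form drawn | CC(C)C[C@@]1(O)C[C@@]2(Oc3cc(OC)cc(OC)c31)[C@@H]1CC[C@@H](C1)C2(C)C | intermediate
11 | (1'R,4'S)-4-isobutyl-5,7-dimethoxy-3',3'-dimethylspiro[2H-chromene-2,2'-bicyclo[2.2.1]heptane], O1 endo | CC(C)CC1=C[C@@]2(Oc3cc(OC)cc(OC)c31)[C@@H]1CC[C@@H](C1)C2(C)C | intermediate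
12 | (2R,4S,1'R,4'S)-4-isobutyl-5,7-dimethoxy-3',3'-dimethylspiro[chromane-2,2'-bicyclo[2.2.1]heptane] | CC(C)C[C@H]1C[C@@]2(Oc3cc(OC)cc(OC)c31)[C@@H]1CC[C@@H](C1)C2(C)C | intermediate
13 | (2R,4S,1'R,4'S)-6,8-dibromo-4-isobutyl-5,7-dimethoxy-3',3'-dimethylspiro[chromane-2,2'-bicyclo[2.2.1]heptane] | CC(C)C[C@H]1C[C@@]2(Oc3c(Br)c(OC)c(Br)c(OC)c31)[C@@H]1CC[C@@H](C1)C2(C)C | intermediate
14 | 6,8-dilithio derivative of 12 | CC(C)C[C@H]1C[C@@]2(Oc3c([Li])c(OC)c([Li])c(OC)c31)[C@@H]1CC[C@@H](C1)C2(C)C | intermediate (not isolated)
15 | (2R,4S,1'R,4'S)-4-isobutyl-5,7-dimethoxy-3',3'-dimethylspiro[chromane-2,2'-bicyclo[2.2.1]heptane]-6,8-dicarbaldehyde | CC(C)C[C@H]1C[C@@]2(Oc3c(C=O)c(OC)c(C=O)c(OC)c31)[C@@H]1CC[C@@H](C1)C2(C)C | intermediate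
16 | (2R,4S,1'R,4'S)-5,7-dihydroxy-4-isobutyl-3',3'-dimethylspiro[chromane-2,2'-bicyclo[2.2.1]heptane]-6,8-dicarbaldehyde (CNP0150011.1) | CC(C)C[C@H]1C[C@@]2(Oc3c(C=O)c(O)c(C=O)c(O)c31)[C@@H]1CC[C@@H](C1)C2(C)C | target

## Step count and least certain steps

Total: 9 steps. Longest linear sequence: 8 steps (1, 2, 4, 5, 6, 7, 8, 9); step 3 is a one-step branch.

**Step 4 (key step).** Three things can go wrong.
- Enolisation of **7**, or electron transfer to it, may compete with carbonyl addition.
- The ring closure may stall at the dialkoxide stage, because a hindered tertiary alkoxide bound to lithium or cerium is a weak nucleophile towards an arene that no longer has an acceptor group. This is the most likely failure.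
- The β-lithio alkoxide may lose Li2O if the temperature rises before the ketone is consumed.

The fallback separates the two events into known operations. It sets out from **4** and **7**: reductive lithiation and CeCl3-mediated addition as above, cold aqueous quench, and isolation of 2-[2-(2-fluoro-4,6-dimethoxyphenyl)-2-hydroxy-4-methylpentyl]-3,3-dimethylbicyclo[2.2.1]heptan-2-endo-ol F1. F1 is then cyclised as its dipotassium salt with KN(SiMe3)2 in DMF at elevated temperature, the standard alkoxide-on-fluoroarene chroman closure, and the route is rejoined at **10**.

**Step 6.** The risk is poor facial selectivity in the delivery of hydrogen to C4. In the same model, the face syn to C1' that must receive hydrogen is screened by H–C1' lying under the ring, while the opposite face is open because C3' is equatorial. A donor that follows the easier approach would give the less stable 4-epimer. The step therefore relies on a product-like transition state.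

The fallback reverses the roles at C4 so that approach and product stability agree. It sets out from **4**, which is annulated under the step 4 conditions with commercial 2-fluoro-4,6-dimethoxybenzaldehyde (COc1cc(F)c(C=O)c(OC)c1) in place of **7**. This partner cannot enolise and is less hindered, and gives (2R,1'R,4'S)-5,7-dimethoxy-3',3'-dimethylspiro[chromane-2,2'-bicyclo[2.2.1]heptan]-4-ol F2. Ionisation with BF3·OEt2 at −78 °C in the presence of 2-methylallyltrimethylsilane (a Hosomi–Sakurai-type benzylic substitution) lets the carbon nucleophile enter C4 on the open face, syn to C3'. The small hydrogen moves to the screened face, giving (2R,4S,1'R,4'S)-5,7-dimethoxy-3',3'-dimethyl-4-(2-methylprop-2-enyl)spiro[chromane-2,2'-bicyclo[2.2.1]heptane] F3. Hydrogenation of the side-chain alkene (H2, Pd/C) rejoins the route at **12**.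

**Step 8.** The risk is incomplete second bromine–lithium exchange, or protonation of an aryllithium before DMF arrives, leaving one position unformylated. The fallback avoids aryl anions. It sets out from **13**: double Suzuki–Miyaura coupling with potassium vinyltrifluoroborate (Pd(OAc)2, SPhos, K2CO3) gives (2R,4S,1'R,4'S)-6,8-diethenyl-4-isobutyl-5,7-dimethoxy-3',3'-dimethylspiro[chromane-2,2'-bicyclo[2.2.1]heptane] F4. Lemieux–Johnson cleavage (OsO4 cat., NaIO4, 2,6-lutidine, dioxane–water) then rejoins the route at **15**.

**Step 9.** Two risks apply: incomplete cleavage of the second methyl ether once the first phenoxide has made the ring electron-rich, and base-induced opening of the pyran by elimination across C2–C3 now that O1 belongs to a good aryloxide leaving group. The fallback reorders the endgame. It sets out from **12**: demethylation with BBr3 at low temperature gives (2R,4S,1'R,4'S)-4-isobutyl-3',3'-dimethylspiro[chromane-2,2'-bicyclo[2.2.1]heptane]-5,7-diol F5. Double Rieche formylation of this free resorcinol (Cl2CHOMe, TiCl4, CH2Cl2, low temperature) arrives directly at **16**, bypassing steps 7 to 9. This sequence exposes the spiro ether to Lewis acids, which is why it is held in reserve.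

## Further compounds

F1 | step 4 | 2-[2-(2-fluoro-4,6-dimethoxyphenyl)-2-hydroxy-4-methylpentyl]-3,3-dimethylbicyclo[2.2.1]heptan-2-endo-ol (both carbinol epimers) | CC(C)CC(O)(C[C@@]1(O)[C@@H]2CC[C@@H](C2)C1(C)C)c1c(F)cc(OC)cc1OC
F2 | step 6 | (2R,1'R,4'S)-5,7-dimethoxy-3',3'-dimethylspiro[chromane-2,2'-bicyclo[2.2.1]heptan]-4-ol (C4 epimers, one drawn) | O[C@H]1C[C@@]2(Oc3cc(OC)cc(OC)c31)[C@@H]1CC[C@@H](C1)C2(C)C
F3 | step 6 | (2R,4S,1'R,4'S)-5,7-dimethoxy-3',3'-dimethyl-4-(2-methylprop-2-enyl)spiro[chromane-2,2'-bicyclo[2.2.1]heptane] | CC(=C)C[C@H]1C[C@@]2(Oc3cc(OC)cc(OC)c31)[C@@H]1CC[C@@H](C1)C2(C)C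
F4 | step 8 | (2R,4S,1'R,4'S)-6,8-diethenyl-4-isobutyl-5,7-dimethoxy-3',3'-dimethylspiro[chromane-2,2'-bicyclo[2.2.1]heptane] | CC(C)C[C@H]1C[C@@]2(Oc3c(C=C)c(OC)c(C=C)c(OC)c31)[C@@H]1CC[C@@H](C1)C2(C)C
F5 | step 9 | (2R,4S,1'R,4'S)-4-isobutyl-3',3'-dimethylspiro[chromane-2,2'-bicyclo[2.2.1]heptane]-5,7-diol | CC(C)C[C@H]1C[C@@]2(Oc3cc(O)cc(O)c31)[C@@H]1CC[C@@H](C1)C2(C)C
A1 | alternative 1 | 6-(diazoacetyl)-4-isobutyl-3,4-dihydro-2H-pyran spiro-fused at C2 to the 3,3-dimethylbicyclo[2.2.1]heptane unit | CC(C)C[C@H]1C[C@@]2(OC(C(=O)C=[N+]=[N-])=C1)[C@@H]1CC[C@@H](C1)C2(C)C
A2 | alternative 1 | tert-butyldimethyl{[3-(triisopropylsilyloxy)prop-2-yn-1-yl]oxy}silane | CC(C)[Si](OC#CCO[Si](C)(C)C(C)(C)C)(C(C)C)C(C)C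
A3 | alternative 1 | 5-hydroxy-7-(triisopropylsilyloxy)-6-(tert-butyldimethylsilyloxymethyl) spiro chroman | CC(C)C[C@H]1C[C@@]2(Oc3cc(O[Si](C(C)C)(C(C)C)C(C)C)c(CO[Si](C)(C)C(C)(C)C)c(O)c31)[C@@H]1CC[C@@H](C1)C2(C)C
A4 | alternative 2 | 2-endo-[3,5-dimethoxy-2-(4-methylpent-1-en-2-yl)phenoxy]-2-exo-ethenyl-3,3-dimethylbicyclo[2.2.1]heptane | C=C[C@@]1(Oc2cc(OC)cc(OC)c2C(=C)CC(C)C)[C@@H]2CC[C@@H](C2)C1(C)C
A5 | alternative 2 | 4-isobutyl-5,7-dimethoxy spiro 2H-chromene (identical with 11) | CC(C)CC1=C[C@@]2(Oc3cc(OC)cc(OC)c31)[C@@H]1CC[C@@H](C1)C2(C)C
A6 | alternative 3 | 2-exo-[(2S)-2-(3,5-dimethoxyphenyl)-4-methylpentyl]-3,3-dimethylbicyclo[2.2.1]heptan-2-endo-ol | CC(C)C[C@@H](C[C@@]1(O)[C@@H]2CC[C@@H](C2)C1(C)C)c1cc(OC)cc(OC)c1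
A7 | alternative 3 | 4-isobutyl-5,7-dimethoxy spiro chroman (identical with 12) | CC(C)C[C@H]1C[C@@]2(Oc3cc(OC)cc(OC)c31)[C@@H]1CC[C@@H](C1)C2(C)C
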